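**Plan**

1. Side chain numbering used here: C1 (=CH2), C2 (C–CH3), C3 (carbinol, R), C4, C5, C6 (=C–CH3), C7 (=CH), C8 (CH2–O–aryl). The benzene ring is the only ring and is bought, not built.
2. Retrosynthetic cuts, in order: the aryl–CH= bond of the hydroxypropenyl arm (Suzuki–Miyaura), C3–OH back to a ketone, C2–C3 (isopropenyl Grignard on a Weinreb amide), C4–C5 together with the C6=C7 geometry (orthoester Claisen), then the isopropenyl–carbinol bond and the ArO–CH2 bond of the rearrangement substrate.
3. Enabling feature: with C3 at the ester level, C3–C4–C5–C6(CH3)=C7 is a γ,δ-unsaturated ester whose E-trisubstituted alkene carries C8H2–OAr on C7. This is the product pattern of an orthoester Claisen rearrangement of a 2-methylallylic alcohol bearing ArOCH2 on its carbinol carbon.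
4. Forward order: phenol O-alkylation, aryloxyacetaldehyde, racemic isopropenyl carbinol, Claisen rearrangement (chain joined at C4–C5), Weinreb amide, isopropenyl ketone, (R)-alcohol, cross-coupling.
5. Stereochemistry: 6E comes from the chair transition state of the Claisen step, 3R from reagent control by the (S)-oxazaborolidine, and the E geometry of the propenol arm is brought in with the boronate.

Key step: step 4

Assumption: boronate 16 is used as the free allylic alcohol (a catalogue pinacol boronate); hydroxyl groups are tolerated in Suzuki–Miyaura couplings, so no protecting group is carried anywhere in the route.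

**Step 1**
Reactants: 1 4-bromo-2,6-dimethoxyphenol; 2 bromoacetaldehyde diethyl acetal (2-bromo-1,1-diethoxyethane)
Product: 3 5-bromo-2-(2,2-diethoxyethoxy)-1,3-dimethoxybenzene
Conditions: K2CO3, DMF, 110 °C
Reagents that add atoms: bromoacetaldehyde diethyl acetal 2, CCOC(CBr)OCC
Why: Williamson ether synthesis in which the phenoxide displaces the primary bromide; the β-alkoxy groups slow the SN2 step, hence the dipolar aprotic solvent and heat, and the aryl bromide is inert to carbonate.

**Step 2**
Reactants: 3 5-bromo-2-(2,2-diethoxyethoxy)-1,3-dimethoxybenzene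
Product: 4 2-(4-bromo-2,6-dimethoxyphenoxy)acetaldehyde
Conditions: 2 M aq. HCl, THF, 50 °C; crude aldehyde dried azeotropically (toluene) and used at once
Reagents that add atoms: water, O
Why: Acid-catalysed acetal hydrolysis; the usual side reaction of aryloxyacetaldehyde acetals, cyclodehydration to a benzofuran, is excluded because both ortho positions carry methoxy groups.

**Step 3**
Reactants: 4 2-(4-bromo-2,6-dimethoxyphenoxy)acetaldehyde; 5 isopropenylmagnesium bromide
Product: 6 rac-1-(4-bromo-2,6-dimethoxyphenoxy)-3-methylbut-3-en-2-ol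
Conditions: 5 (1.3 equiv), THF, −78 → 0 °C; sat. aq. NH4Cl
Reagents that add atoms: isopropenylmagnesium bromide 5, C=C(C)[Mg]Br
Why: Grignard 1,2-addition to an aldehyde; an alkenylmagnesium halide does not exchange with the electron-rich aryl bromide at low temperature, and the racemate is sufficient because this stereocentre is erased in step 4.

**Step 4**
Reactants: 6 rac-1-(4-bromo-2,6-dimethoxyphenoxy)-3-methylbut-3-en-2-ol; 7 triethyl orthoacetate
Product: 10 ethyl (E)-6-(4-bromo-2,6-dimethoxyphenoxy)-4-methylhex-4-enoate, via mixed orthoester 8 (not isolated), via ketene acetal 9 (not isolated)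
Conditions: 7 (7 equiv), EtCO2H (0.1 equiv), 135–140 °C, EtOH distilled off
Reagents that add atoms: triethyl orthoacetate 7, CC(OCC)(OCC)OCC
Why: Propionic acid catalyses replacement of one ethoxy group of 7 by the secondary allylic alcohol to give mixed orthoester 8, which loses ethanol to ketene acetal 9; 9 then undergoes a concerted suprafacial [3,3]-sigmatropic shift through a chair transition state that bonds the ketene-acetal CH2 (future C4) to the terminal =CH2 of the isopropenyl group (future C5), cleaves the carbinol C–O bond and shifts the double bond to C6=C7. The closest known reaction type is the Johnson orthoester Claisen rearrangement of 2-methylalk-1-en-3-ols to (E)-4-methylalk-4-enoates. No ring is closed and no stereocentre is created; the carbinol centre of 6 becomes sp2, which is why racemic 6 can be used. The selectivity needed is the E geometry of the new trisubstituted alkene, and it should follow from the chair in which the ArOCH2 group on the carbinol carbon is pseudo-equatorial, because the pseudo-axial arrangement would clash 1,3-diaxially with the ethoxy group on the ketene-acetal carbon. The allyl aryl ether in 10 should survive the temperature because an aromatic Claisen rearrangement has no free ortho or para position to end on (two methoxy groups and bromine), and the weak carboxylic acid should not ionise it.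

**Step 5**
Reactants: 10 ethyl (E)-6-(4-bromo-2,6-dimethoxyphenoxy)-4-methylhex-4-enoate; 11 N,O-dimethylhydroxylamine hydrochloride
Product: 12 (E)-6-(4-bromo-2,6-dimethoxyphenoxy)-N-methoxy-N,4-dimethylhex-4-enamide
Conditions: 11 (1.6 equiv), i-PrMgCl (3.2 equiv), THF, −20 → 0 °C; sat. aq. NH4Cl
Reagents that add atoms: N,O-dimethylhydroxylamine hydrochloride 11, CNOC.Cl
Why: Direct aminolysis of the ester by the chloromagnesium amide generated in the flask (Weinreb amide synthesis); at −20 °C i-PrMgCl neither adds to the ester nor exchanges with the electron-rich aryl bromide.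

**Step 6**
Reactants: 12 (E)-6-(4-bromo-2,6-dimethoxyphenoxy)-N-methoxy-N,4-dimethylhex-4-enamide; 5 isopropenylmagnesium bromide
Product: 14 (6E)-8-(4-bromo-2,6-dimethoxyphenoxy)-2,6-dimethylocta-1,6-dien-3-one, via tetrahedral magnesium adduct 13 (not isolated)
Conditions: 5 (2.5 equiv), THF, 0 °C; poured into cold sat. aq. NH4Cl
Reagents that add atoms: isopropenylmagnesium bromide 5, C=C(C)[Mg]Br
Why: Weinreb ketone synthesis in which the chelated tetrahedral adduct 13 persists until work-up, so only one isopropenyl group is delivered and the enone is released in the cold buffered quench, where the liberated amine is protonated and cannot add in conjugate fashion.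

**Step 7**
Reactants: 14 (6E)-8-(4-bromo-2,6-dimethoxyphenoxy)-2,6-dimethylocta-1,6-dien-3-one
Product: 15 (3R,6E)-8-(4-bromo-2,6-dimethoxyphenoxy)-2,6-dimethylocta-1,6-dien-3-ol
Conditions: (S)-2-methyl-CBS-oxazaborolidine (0.2 equiv), catecholborane (1.8 equiv), toluene, −78 °C; MeOH, then aq. NaOH wash
Reagents that add atoms: none
Why: Corey–Bakshi–Shibata reduction in which the ketone binds the ring boron with the isopropenyl group (the large, sp2-branched substituent) directed away from the catalyst, so the nitrogen-bound borane delivers hydride to the Si face and sets C3 as R (the same sense as acetophenone to (R)-1-phenylethanol with this catalyst); catecholborane at −78 °C reduces 1,2 and does not hydroborate the two alkenes.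

**Step 8**
Reactants: 15 (3R,6E)-8-(4-bromo-2,6-dimethoxyphenoxy)-2,6-dimethylocta-1,6-dien-3-ol; 16 (E)-3-(4,4,5,5-tetramethyl-1,3,2-dioxaborolan-2-yl)prop-2-en-1-ol
Product: 17 (3R,6E)-8-{4-[(1E)-3-hydroxyprop-1-en-1-yl]-2,6-dimethoxyphenoxy}-2,6-dimethylocta-1,6-dien-3-ol (CNP0161487.1)
Conditions: 16 (1.5 equiv), Pd(dppf)Cl2 (5 mol %), K2CO3 (3 equiv), degassed 1,4-dioxane/H2O, 80 °C
Reagents that add atoms: (E)-3-(4,4,5,5-tetramethyl-1,3,2-dioxaborolan-2-yl)prop-2-en-1-ol 16, OC/C=C/B1OC(C)(C)C(C)(C)O1
Why: Suzuki–Miyaura coupling by oxidative addition of zerovalent palladium into the unhindered aryl bromide, transmetalation of the alkenyl boronate with retention of its E geometry and reductive elimination; the free hydroxyl groups are tolerated, the γ,γ-disubstituted allyl aryl ether is a poor substrate for allylic ionisation, and the C3 stereocentre is not touched.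

**Compound list**

1 | 4-bromo-2,6-dimethoxyphenol | Oc1c(OC)cc(Br)cc1OC | starting material
2 | bromoacetaldehyde diethyl acetal (2-bromo-1,1-diethoxyethane) | CCOC(CBr)OCC | starting material
3 | 5-bromo-2-(2,2-diethoxyethoxy)-1,3-dimethoxybenzene | CCOC(COc1c(OC)cc(Br)cc1OC)OCC | intermediate
4 | 2-(4-bromo-2,6-dimethoxyphenoxy)acetaldehyde | O=CCOc1c(OC)cc(Br)cc1OC | intermediate
5 | isopropenylmagnesium bromide | C=C(C)[Mg]Br | starting material
6 | rac-1-(4-bromo-2,6-dimethoxyphenoxy)-3-methylbut-3-en-2-ol | C=C(C)C(O)COc1c(OC)cc(Br)cc1OC | intermediate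
7 | triethyl orthoacetate | CC(OCC)(OCC)OCC | starting material
8 | 5-bromo-2-{[2-(1,1-diethoxyethoxy)-3-methylbut-3-en-1-yl]oxy}-1,3-dimethoxybenzene (mixed orthoester, racemic, not isolated) | C=C(C)C(COc1c(OC)cc(Br)cc1OC)OC(C)(OCC)OCC | intermediate
9 | 5-bromo-2-({2-[(1-ethoxyethenyl)oxy]-3-methylbut-3-en-1-yl}oxy)-1,3-dimethoxybenzene (ketene acetal, racemic, not isolated) | C=C(C)C(COc1c(OC)cc(Br)cc1OC)OC(=C)OCC | intermediate
10 | ethyl (E)-6-(4-bromo-2,6-dimethoxyphenoxy)-4-methylhex-4-enoate | CCOC(=O)CC/C(C)=C/COc1c(OC)cc(Br)cc1OC | intermediate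
11 | N,O-dimethylhydroxylamine hydrochloride | CNOC.Cl | starting material
12 | (E)-6-(4-bromo-2,6-dimethoxyphenoxy)-N-methoxy-N,4-dimethylhex-4-enamide | CON(C)C(=O)CC/C(C)=C/COc1c(OC)cc(Br)cc1OC | intermediate
13 | bromomagnesium (6E)-8-(4-bromo-2,6-dimethoxyphenoxy)-3-[methoxy(methyl)amino]-2,6-dimethylocta-1,6-dien-3-olate (tetrahedral adduct, racemic, not isolated) | C=C(C)C(O[Mg]Br)(N(C)OC)CC/C(C)=C/COc1c(OC)cc(Br)cc1OC | intermediate
14 | (6E)-8-(4-bromo-2,6-dimethoxyphenoxy)-2,6-dimethylocta-1,6-dien-3-one | C=C(C)C(=O)CC/C(C)=C/COc1c(OC)cc(Br)cc1OC | intermediate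
15 | (3R,6E)-8-(4-bromo-2,6-dimethoxyphenoxy)-2,6-dimethylocta-1,6-dien-3-ol | C=C(C)[C@H](O)CC/C(C)=C/COc1c(OC)cc(Br)cc1OC | intermediate
16 | (E)-3-(4,4,5,5-tetramethyl-1,3,2-dioxaborolan-2-yl)prop-2-en-1-ol | OC/C=C/B1OC(C)(C)C(C)(C)O1 | starting material
17 | (3R,6E)-8-{4-[(1E)-3-hydroxyprop-1-en-1-yl]-2,6-dimethoxyphenoxy}-2,6-dimethylocta-1,6-dien-3-ol | C=C(C)[C@H](O)CC/C(C)=C/COc1c(OC)cc(/C=C/CO)cc1OC | target

**Totals**

Total step count: 8. Longest linear sequence: 8 steps, from 1 to 17.

**Steps most likely to fail**

Step 7. The two carbonyl substituents, isopropenyl and a primary alkyl chain, differ less in size than the pair in aryl alkyl ketones, so facial discrimination may be poor. Some 1,4-reduction may also compete. The fallback sets out from 14 and comes back at 15. Luche reduction of 14 (NaBH4, CeCl3·7H2O, MeOH, 0 °C) should give the racemic alcohol rac-(6E)-8-(4-bromo-2,6-dimethoxyphenoxy)-2,6-dimethylocta-1,6-dien-3-ol F1. A Sharpless kinetic resolution follows (Ti(OiPr)4, L-(+)-diisopropyl tartrate, t-BuOOH, 4 Å molecular sieves, CH2Cl2, −20 °C, taken a little past half conversion). With this tartrate the (S)-carbinol is the fast-reacting enantiomer and should be converted into the epoxy alcohol (1S,4E)-6-(4-bromo-2,6-dimethoxyphenoxy)-4-methyl-1-[(2R)-2-methyloxiran-2-yl]hex-4-en-1-ol F2, which is removed by chromatography. The slow-reacting (R)-alcohol 15 is recovered. The C6=C7 alkene is not part of an allylic alcohol and should be left alone by the titanium–tartrate oxidant.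

Step 4. At 140 °C with acid present, the electron-rich phenoxide may ionise away from the allylic position of the product. The mixed orthoester may also eliminate instead of rearranging, and geometric control may erode. The fallback sets out from 6 and comes back at 12, keeping the same C4–C5 bond formation but under basic conditions at or below room temperature. Acetylation of 6 (Ac2O, pyridine, DMAP, CH2Cl2) should give 1-(4-bromo-2,6-dimethoxyphenoxy)-3-methylbut-3-en-2-yl acetate F3. Ireland–Claisen rearrangement (LiN(SiMe3)2, Me3SiCl, Et3N, THF, −78 °C → room temperature) would pass through the trimethylsilyl ketene acetal 5-bromo-1,3-dimethoxy-2-[(3-methyl-2-{[1-(trimethylsilyloxy)ethenyl]oxy}but-3-en-1-yl)oxy]benzene F4. The chair [3,3] shift then gives trimethylsilyl (E)-6-(4-bromo-2,6-dimethoxyphenoxy)-4-methylhex-4-enoate F5, which aqueous work-up hydrolyses to (E)-6-(4-bromo-2,6-dimethoxyphenoxy)-4-methylhex-4-enoic acid F6. Amide coupling of F6 with 11 (EDC·HCl, HOBt, i-Pr2NEt, CH2Cl2) gives Weinreb amide 12.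

Step 8. Protodeboronation or homocoupling of the hydroxypropenyl boronate in aqueous base may outrun a slow oxidative addition into the electron-rich aryl bromide. While the catalyst idles, zerovalent palladium may also begin to ionise the allylic aryl ether. The fallback sets out from 15 and comes back at 17, replacing the boronate by a robust olefin and adjusting the oxidation level afterwards. A Heck reaction of 15 with excess ethyl acrylate (Pd(OAc)2, P(o-tol)3, Et3N, DMF, 90 °C) should give ethyl (E)-3-(4-{[(2E,6R)-6-hydroxy-3,7-dimethylocta-2,7-dien-1-yl]oxy}-3,5-dimethoxyphenyl)prop-2-enoate F7. 1,2-Reduction of the ester with i-Bu2AlH (excess, CH2Cl2, −78 °C) then gives 17.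

**Further compounds**

F1 | step 7 | rac-(6E)-8-(4-bromo-2,6-dimethoxyphenoxy)-2,6-dimethylocta-1,6-dien-3-ol | C=C(C)C(O)CC/C(C)=C/COc1c(OC)cc(Br)cc1OC
F2 | step 7 | (1S,4E)-6-(4-bromo-2,6-dimethoxyphenoxy)-4-methyl-1-[(2R)-2-methyloxiran-2-yl]hex-4-en-1-ol | C[C@@]1(CO1)[C@@H](O)CC/C(C)=C/COc1c(OC)cc(Br)cc1OC
F3 | step 4 | 1-(4-bromo-2,6-dimethoxyphenoxy)-3-methylbut-3-en-2-yl acetate (racemic) | CC(=O)OC(COc1c(OC)cc(Br)cc1OC)C(C)=C
F4 | step 4 | 5-bromo-1,3-dimethoxy-2-[(3-methyl-2-{[1-(trimethylsilyloxy)ethenyl]oxy}but-3-en-1-yl)oxy]benzene (racemic) | C=C(O[Si](C)(C)C)OC(COc1c(OC)cc(Br)cc1OC)C(C)=C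
F5 | step 4 | trimethylsilyl (E)-6-(4-bromo-2,6-dimethoxyphenoxy)-4-methylhex-4-enoate | C[Si](C)(C)OC(=O)CC/C(C)=C/COc1c(OC)cc(Br)cc1OC
F6 | step 4 | (E)-6-(4-bromo-2,6-dimethoxyphenoxy)-4-methylhex-4-enoic acid | OC(=O)CC/C(C)=C/COc1c(OC)cc(Br)cc1OC
F7 | step 8 | ethyl (E)-3-(4-{[(2E,6R)-6-hydroxy-3,7-dimethylocta-2,7-dien-1-yl]oxy}-3,5-dimethoxyphenyl)prop-2-enoate | C=C(C)[C@H](O)CC/C(C)=C/COc1c(OC)cc(/C=C/C(=O)OCC)cc1OC
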